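**Retrosynthetic overview**
- The route rests on ring A (C4a, C5, C6, C7, C8, C8a). Its oxygens at C5 and C7 stand 1,3 across the unsubstituted C6, a β-dicarbonyl pattern, so C5–C6 is cut as a Claisen bond between an ester carbon (C5, on C4a) and a methyl ketone (C6–C7, on C8). Both sit cis on the C8a=C4a bond of a 4-pyranone (ring C) that already holds O1, which fixes the side chain at C8.
- The methyl ketone comes from lateral C-acetylation of the 2-alkyl group (future C8) of a methyl 5-aryl-2-alkyl-4-oxo-4H-pyran-3-carboxylate that already carries the silyl-protected side chain.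
- Ring C is cut at O1–C2 and C2–C3: DMF-DMA supplies C2 to a 2-acyl-β-keto ester, made by C-acylation of a chain β-keto ester (acetoacetate dianion plus side-chain iodide) with the ring B arylacetyl chloride.
- Ring order: ring B is bought, ring C closes in step 7, ring A closes in step 9; desilylation and hydrogenolysis finish.

Key step: step 9

Assumption: the Dieckmann precursor is used as the racemate; its single stereocentre (the future C8) becomes an aromatic carbon, and the target has no stereocentre.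

**Step 1**
Reactants: 1 3-methylbutane-1,3-diol
Product: 2 4-iodo-2-methylbutan-2-ol
Conditions: I2, PPh3, imidazole, CH2Cl2, 0 °C to rt
Reagents that add atoms: iodine, II
Why: Appel-type iodination activates only the unhindered primary hydroxyl as its alkoxyphosphonium salt, and SN2 displacement by iodide should leave the tertiary alcohol untouched.

**Step 2**
Reactants: 2 4-iodo-2-methylbutan-2-ol
Product: 3 triethyl[(4-iodo-2-methylbutan-2-yl)oxy]silane
Conditions: Et3SiOTf, 2,6-lutidine, CH2Cl2, −78 to 0 °C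
Reagents that add atoms: triethylsilyl trifluoromethanesulfonate, CC[Si](CC)(CC)OS(=O)(=O)C(F)(F)F
Why: Silylation of a hindered tertiary alcohol with a silyl triflate and a hindered pyridine base is standard, and the primary iodide is inert to it.

**Step 3**
Reactants: 4 methyl acetoacetate; 3 triethyl[(4-iodo-2-methylbutan-2-yl)oxy]silane
Product: 5 methyl 7-methyl-3-oxo-7-[(triethylsilyl)oxy]octanoate
Conditions: NaH, THF, 0 °C; n-BuLi, 0 °C; then 3, 0 °C to rt; AcOH quench
Reagents that add atoms: none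
Why: γ-Alkylation of the acetoacetate dianion: the more basic terminal carbanion is alkylated by the primary iodide while the stabilised C2 enolate stays untouched.

**Step 4**
Reactants: 6 (2,4-dihydroxyphenyl)acetic acid
Product: 7 benzyl [2,4-bis(benzyloxy)phenyl]acetate
Conditions: BnBr, K2CO3, DMF, 60 °C
Reagents that add atoms: benzyl bromide, BrCc1ccccc1
Why: Williamson etherification of both phenols together with O-alkylation of the carboxylate should give the tribenzyl compound.

**Step 5**
Reactants: 7 benzyl [2,4-bis(benzyloxy)phenyl]acetate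
Product: 8 [2,4-bis(benzyloxy)phenyl]acetic acid
Conditions: NaOH, THF/MeOH/H2O, 50 °C; then aq HCl
Reagents that add atoms: sodium hydroxide, [Na+].[OH-]
Why: Saponification cleaves the benzyl ester, and aryl benzyl ethers are stable to hydroxide.

**Step 6**
Reactants: 8 [2,4-bis(benzyloxy)phenyl]acetic acid; 5 methyl 7-methyl-3-oxo-7-[(triethylsilyl)oxy]octanoate
Product: 10 methyl 2-{[2,4-bis(benzyloxy)phenyl]acetyl}-7-methyl-3-oxo-7-[(triethylsilyl)oxy]octanoate, via acid chloride 9 (not isolated)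
Conditions: (COCl)2, DMF (cat.), CH2Cl2, 0 °C to rt, evaporate; then 5, MgCl2, pyridine, CH2Cl2, 0 °C to rt
Reagents that add atoms: none
Why: Acid chloride formation under Vilsmeier catalysis is followed by C-acylation of the magnesium chelate of the β-keto ester, which directs the acyl group to carbon and should give the 2-acyl-β-keto ester as its enol chelate.

**Step 7**
Reactants: 10 methyl 2-{[2,4-bis(benzyloxy)phenyl]acetyl}-7-methyl-3-oxo-7-[(triethylsilyl)oxy]octanoate
Product: 12 methyl 5-[2,4-bis(benzyloxy)phenyl]-2-{4-methyl-4-[(triethylsilyl)oxy]pentyl}-4-oxo-4H-pyran-3-carboxylate, via enaminone 11 (not isolated)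
Conditions: DMF-DMA, PhMe, 90 °C; then AcOH, 50 °C
Reagents that add atoms: N,N-dimethylformamide dimethyl acetal, COC(OC)N(C)C
Why: Aminomethylenation should occur at the most acidic free methylene, the benzylic CH2 between aryl and ketone (as in the deoxybenzoin route to isoflavones), and the enol oxygen of the neighbouring ketone then closes ring C by addition–elimination with loss of dimethylamine, as 2-acyl-1,3-diketones do in giving fused 4-pyranones.

**Step 8**
Reactants: 12 methyl 5-[2,4-bis(benzyloxy)phenyl]-2-{4-methyl-4-[(triethylsilyl)oxy]pentyl}-4-oxo-4H-pyran-3-carboxylate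
Product: 13 methyl 5-[2,4-bis(benzyloxy)phenyl]-2-{6-methyl-2-oxo-6-[(triethylsilyl)oxy]heptan-3-yl}-4-oxo-4H-pyran-3-carboxylate (racemic)
Conditions: LiN(SiMe3)2 (2.2 equiv), THF, −78 °C; N-acetylimidazole, −78 to −20 °C; AcOH quench
Reagents that add atoms: 1-acetylimidazole, CC(=O)n1ccnc1
Why: Lateral Claisen-type acylation of a 2-alkyl-4-pyranone: the 2-CH2 group is acidified vinylogously by C4=O and the 3-ester, its lithium dienolate should react with the acyl imidazole at the exocyclic carbon, and the second equivalent of base holds the more acidic product as its enolate until the quench.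

**Step 9**
Reactants: 13 methyl 5-[2,4-bis(benzyloxy)phenyl]-2-{6-methyl-2-oxo-6-[(triethylsilyl)oxy]heptan-3-yl}-4-oxo-4H-pyran-3-carboxylate (racemic)
Product: 14 3-[2,4-bis(benzyloxy)phenyl]-5,7-dihydroxy-8-{3-methyl-3-[(triethylsilyl)oxy]butyl}-4H-chromen-4-one
Conditions: LiN(SiMe3)2 (3.5 equiv), THF, −78 °C to rt; AcOH quench
Reagents that add atoms: none
Why: Proposed new method: the first equivalent of base removes the doubly activated C8–H, further base converts part of this monoanion into the dianion at the acetyl methyl group (C6), and this terminal enolate adds to the ester carbonyl (C5) held cis to it on the C8a=C4a bond, so that loss of methoxide forms C5–C6 and the product is trapped at once as the bis-phenoxide of 14, which makes the closure irreversible. The closest known reactions are the base-induced Claisen (Dieckmann) closure of methyl 2-(2-oxopropyl)benzoates to naphthalene-1,3-diols and of δ-keto esters to cyclohexane-1,3-diones; new here is that a 4-pyranone, not a benzene ring or a saturated chain, carries the two partners. Ring A closes in the 6-(enolexo)-exo-trig mode. No stereocentre is formed, and the only stereocentre of racemic 13 (C8) becomes an aromatic carbon. The step needs C-acylation at the ester in preference to conjugate addition at C2 of the pyranone and to O-acylation by the enolate oxygen on C7 (an enol lactone); the hindered, non-nucleophilic amide base should leave C2 alone, and the liberated methoxide can reopen any enol lactone so that material drains to the aromatic product. Because O1 is already the ring oxygen of the pyranone, the side chain can only end at C8 and no 6-alkyl isomer can arise.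

**Step 10**
Reactants: 14 3-[2,4-bis(benzyloxy)phenyl]-5,7-dihydroxy-8-{3-methyl-3-[(triethylsilyl)oxy]butyl}-4H-chromen-4-one
Product: 15 3-[2,4-bis(benzyloxy)phenyl]-5,7-dihydroxy-8-(3-hydroxy-3-methylbutyl)-4H-chromen-4-one
Conditions: Bu4NF, AcOH, THF, rt to 40 °C
Reagents that add atoms: none
Why: Fluoride-induced desilylation, with acetic acid buffering so that ring C is not opened by base and the tertiary alcohol does not cyclise onto the 7-hydroxyl.

**Step 11**
Reactants: 15 3-[2,4-bis(benzyloxy)phenyl]-5,7-dihydroxy-8-(3-hydroxy-3-methylbutyl)-4H-chromen-4-one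
Product: 16 2,3-dehydrokievitone hydrate, 3-(2,4-dihydroxyphenyl)-5,7-dihydroxy-8-(3-hydroxy-3-methylbutyl)-4H-chromen-4-one
Conditions: H2 (1 atm), Pd/C, EtOAc/MeOH, rt
Reagents that add atoms: none
Why: Catalytic hydrogenolysis of the two aryl benzyl ethers should be much faster at 1 atm than reduction of the C2=C3 bond, and the reaction is stopped after uptake of two equivalents of hydrogen.

**Compound list**
1 | 3-methylbutane-1,3-diol | CC(C)(O)CCO | starting material
2 | 4-iodo-2-methylbutan-2-ol | CC(C)(O)CCI | intermediate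
3 | triethyl[(4-iodo-2-methylbutan-2-yl)oxy]silane | CC(C)(CCI)O[Si](CC)(CC)CC | intermediate
4 | methyl acetoacetate | COC(=O)CC(C)=O | starting material
5 | methyl 7-methyl-3-oxo-7-[(triethylsilyl)oxy]octanoate | COC(=O)CC(=O)CCCC(C)(C)O[Si](CC)(CC)CC | intermediate
6 | (2,4-dihydroxyphenyl)acetic acid | OC(=O)Cc1ccc(O)cc1O | starting material
7 | benzyl [2,4-bis(benzyloxy)phenyl]acetate | O=C(Cc1ccc(OCc2ccccc2)cc1OCc1ccccc1)OCc1ccccc1 | intermediate
8 | [2,4-bis(benzyloxy)phenyl]acetic acid | OC(=O)Cc1ccc(OCc2ccccc2)cc1OCc1ccccc1 | intermediate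
9 | [2,4-bis(benzyloxy)phenyl]acetyl chloride (not isolated) | ClC(=O)Cc1ccc(OCc2ccccc2)cc1OCc1ccccc1 | intermediate
10 | methyl 2-{[2,4-bis(benzyloxy)phenyl]acetyl}-7-methyl-3-oxo-7-[(triethylsilyl)oxy]octanoate (drawn as the triketo tautomer) | COC(=O)C(C(=O)Cc1ccc(OCc2ccccc2)cc1OCc1ccccc1)C(=O)CCCC(C)(C)O[Si](CC)(CC)CC | intermediate
11 | methyl 2-{2-[2,4-bis(benzyloxy)phenyl]-3-(dimethylamino)prop-2-enoyl}-7-methyl-3-oxo-7-[(triethylsilyl)oxy]octanoate (not isolated, alkene geometry not defined) | COC(=O)C(C(=O)C(=CN(C)C)c1ccc(OCc2ccccc2)cc1OCc1ccccc1)C(=O)CCCC(C)(C)O[Si](CC)(CC)CC | intermediate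
12 | methyl 5-[2,4-bis(benzyloxy)phenyl]-2-{4-methyl-4-[(triethylsilyl)oxy]pentyl}-4-oxo-4H-pyran-3-carboxylate | COC(=O)c1c(CCCC(C)(C)O[Si](CC)(CC)CC)occ(-c2ccc(OCc3ccccc3)cc2OCc2ccccc2)c1=O | intermediate
13 | methyl 5-[2,4-bis(benzyloxy)phenyl]-2-{6-methyl-2-oxo-6-[(triethylsilyl)oxy]heptan-3-yl}-4-oxo-4H-pyran-3-carboxylate (racemic) | COC(=O)c1c(C(CCC(C)(C)O[Si](CC)(CC)CC)C(C)=O)occ(-c2ccc(OCc3ccccc3)cc2OCc2ccccc2)c1=O | intermediate
14 | 3-[2,4-bis(benzyloxy)phenyl]-5,7-dihydroxy-8-{3-methyl-3-[(triethylsilyl)oxy]butyl}-4H-chromen-4-one | CC(C)(O[Si](CC)(CC)CC)CCc1c(O)cc(O)c2c(=O)c(-c3ccc(OCc4ccccc4)cc3OCc3ccccc3)coc12 | intermediate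
15 | 3-[2,4-bis(benzyloxy)phenyl]-5,7-dihydroxy-8-(3-hydroxy-3-methylbutyl)-4H-chromen-4-one | CC(C)(O)CCc1c(O)cc(O)c2c(=O)c(-c3ccc(OCc4ccccc4)cc3OCc3ccccc3)coc12 | intermediate
16 | 2,3-dehydrokievitone hydrate | CC(C)(O)CCc1c(O)cc(O)c2c(=O)c(-c3ccc(O)cc3O)coc12 | target

**Totals**
Total step count: 11. Longest linear sequence: 9 steps (steps 1, 2, 3, 6, 7, 8, 9, 10, 11).

**Steps most likely to fail**

*Step 9.* The amide base may not generate enough dianion, so that 13 is returned. The enolate oxygen may acylate in place of carbon and divert material to an enol lactone. The rotamer with the acetyl group away from the ester may dominate, or the pyranone may be opened by base at C2.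

The fallback uses known chemistry and closes ring C last on a preformed ring A; it sets out from iodide 3 and comes back at target 16.
- Commercial 1-[2,4-bis(benzyloxy)-6-hydroxyphenyl]ethanone is iodinated ortho to the free phenol (BnMe3N·ICl2, NaHCO3, CH2Cl2/MeOH) to give 1-[4,6-bis(benzyloxy)-2-hydroxy-3-iodophenyl]ethanone F1. This places the future C8 next to the future O1.
- Iodide 3 is converted by iodine–lithium exchange (t-BuLi, Et2O, −78 °C) and B-methoxy-9-BBN into its B-alkyl borinate. Suzuki–Miyaura coupling with F1 (PdCl2(dppf), K3PO4, DMF, 60 °C) should give 1-{4,6-bis(benzyloxy)-2-hydroxy-3-[3-methyl-3-(triethylsilyloxy)butyl]phenyl}ethanone F2.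
- DMF-DMA (PhMe, 90 °C) gives (E)-1-{4,6-bis(benzyloxy)-2-hydroxy-3-[3-methyl-3-(triethylsilyloxy)butyl]phenyl}-3-(dimethylamino)prop-2-en-1-one F3.
- I2 in CHCl3/pyridine closes ring C and iodinates C3 to give 5,7-bis(benzyloxy)-3-iodo-8-[3-methyl-3-(triethylsilyloxy)butyl]-4H-chromen-4-one F4.
- Suzuki–Miyaura coupling with [2,4-bis(benzyloxy)phenyl]boronic acid (Pd(PPh3)4, Na2CO3, DME/H2O, 80 °C) gives 5,7-bis(benzyloxy)-3-[2,4-bis(benzyloxy)phenyl]-8-[3-methyl-3-(triethylsilyloxy)butyl]-4H-chromen-4-one F5.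
- Bu4NF in THF removes the silyl group to give 5,7-bis(benzyloxy)-3-[2,4-bis(benzyloxy)phenyl]-8-(3-hydroxy-3-methylbutyl)-4H-chromen-4-one F6.
- Hydrogenolysis of the four benzyl ethers (H2, Pd/C, EtOAc/MeOH) returns to 16.

*Step 8.* The hindered, strongly stabilised secondary dienolate may react slowly, may be acylated on oxygen, or may be quenched by proton transfer from the more acidic product.

The fallback moves the acylation to an unhindered methyl group and forms the C8–chain bond by alkylation; it sets out from acid 8 and comes back at 13.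
- Acid 8, via its chloride 9, C-acylates methyl acetoacetate 4 (MgCl2, pyridine, CH2Cl2) to give methyl 2-acetyl-4-[2,4-bis(benzyloxy)phenyl]-3-oxobutanoate F7.
- DMF-DMA condenses at the benzylic methylene to give methyl 2-acetyl-4-[2,4-bis(benzyloxy)phenyl]-5-(dimethylamino)-3-oxopent-4-enoate F8.
- AcOH closes F8 to methyl 5-[2,4-bis(benzyloxy)phenyl]-2-methyl-4-oxo-4H-pyran-3-carboxylate F9.
- Lateral acetylation of the 2-methyl group (LiN(SiMe3)2, N-acetylimidazole, THF, −78 °C) gives methyl 5-[2,4-bis(benzyloxy)phenyl]-4-oxo-2-(2-oxopropyl)-4H-pyran-3-carboxylate F10.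
- C-alkylation of the doubly activated methylene of F10 with iodide 3 (Cs2CO3, DMF, 40 °C) returns to 13.

*Step 7.* The acetal may methylate the enol oxygen, the liberated amine and methanol may deacylate the triacylmethane, or condensation may take place at the chain methylene.

The fallback attaches ring B by cross-coupling to a preformed iodopyranone; it sets out from β-keto ester 5 and comes back at 12.
- 5 is C-acetylated (AcCl, MgCl2, pyridine, CH2Cl2) to give methyl 2-acetyl-7-methyl-3-oxo-7-[(triethylsilyl)oxy]octanoate F11.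
- DMF-DMA condenses at the acetyl methyl group to give methyl 2-[3-(dimethylamino)prop-2-enoyl]-7-methyl-3-oxo-7-[(triethylsilyl)oxy]octanoate F12.
- I2 in CHCl3/pyridine closes and iodinates F12 to give methyl 5-iodo-2-{4-methyl-4-[(triethylsilyl)oxy]pentyl}-4-oxo-4H-pyran-3-carboxylate F13.
- Suzuki–Miyaura coupling with [2,4-bis(benzyloxy)phenyl]boronic acid (Pd(PPh3)4, K2CO3, dioxane/H2O, 80 °C) returns to 12.

**Further compounds**
F1 | step 9 | 1-[4,6-bis(benzyloxy)-2-hydroxy-3-iodophenyl]ethanone | CC(=O)c1c(O)c(I)c(OCc2ccccc2)cc1OCc1ccccc1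
F2 | step 9 | 1-{4,6-bis(benzyloxy)-2-hydroxy-3-[3-methyl-3-(triethylsilyloxy)butyl]phenyl}ethanone | CC(=O)c1c(O)c(CCC(C)(C)O[Si](CC)(CC)CC)c(OCc2ccccc2)cc1OCc1ccccc1
F3 | step 9 | (E)-1-{4,6-bis(benzyloxy)-2-hydroxy-3-[3-methyl-3-(triethylsilyloxy)butyl]phenyl}-3-(dimethylamino)prop-2-en-1-one | CN(C)/C=C/C(=O)c1c(O)c(CCC(C)(C)O[Si](CC)(CC)CC)c(OCc2ccccc2)cc1OCc1ccccc1
F4 | step 9 | 5,7-bis(benzyloxy)-3-iodo-8-[3-methyl-3-(triethylsilyloxy)butyl]-4H-chromen-4-one | CC(C)(O[Si](CC)(CC)CC)CCc1c(OCc2ccccc2)cc(OCc2ccccc2)c2c(=O)c(I)coc12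
F5 | step 9 | 5,7-bis(benzyloxy)-3-[2,4-bis(benzyloxy)phenyl]-8-[3-methyl-3-(triethylsilyloxy)butyl]-4H-chromen-4-one | CC(C)(O[Si](CC)(CC)CC)CCc1c(OCc2ccccc2)cc(OCc2ccccc2)c2c(=O)c(-c3ccc(OCc4ccccc4)cc3OCc3ccccc3)coc12
F6 | step 9 | 5,7-bis(benzyloxy)-3-[2,4-bis(benzyloxy)phenyl]-8-(3-hydroxy-3-methylbutyl)-4H-chromen-4-one | CC(C)(O)CCc1c(OCc2ccccc2)cc(OCc2ccccc2)c2c(=O)c(-c3ccc(OCc4ccccc4)cc3OCc3ccccc3)coc12
F7 | step 8 | methyl 2-acetyl-4-[2,4-bis(benzyloxy)phenyl]-3-oxobutanoate | COC(=O)C(C(C)=O)C(=O)Cc1ccc(OCc2ccccc2)cc1OCc1ccccc1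
F8 | step 8 | methyl 2-acetyl-4-[2,4-bis(benzyloxy)phenyl]-5-(dimethylamino)-3-oxopent-4-enoate | COC(=O)C(C(C)=O)C(=O)C(=CN(C)C)c1ccc(OCc2ccccc2)cc1OCc1ccccc1
F9 | step 8 | methyl 5-[2,4-bis(benzyloxy)phenyl]-2-methyl-4-oxo-4H-pyran-3-carboxylate | COC(=O)c1c(C)occ(-c2ccc(OCc3ccccc3)cc2OCc2ccccc2)c1=O
F10 | step 8 | methyl 5-[2,4-bis(benzyloxy)phenyl]-4-oxo-2-(2-oxopropyl)-4H-pyran-3-carboxylate | COC(=O)c1c(CC(C)=O)occ(-c2ccc(OCc3ccccc3)cc2OCc2ccccc2)c1=O
F11 | step 7 | methyl 2-acetyl-7-methyl-3-oxo-7-[(triethylsilyl)oxy]octanoate | COC(=O)C(C(C)=O)C(=O)CCCC(C)(C)O[Si](CC)(CC)CC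
F12 | step 7 | methyl 2-[3-(dimethylamino)prop-2-enoyl]-7-methyl-3-oxo-7-[(triethylsilyl)oxy]octanoate | COC(=O)C(C(=O)/C=C/N(C)C)C(=O)CCCC(C)(C)O[Si](CC)(CC)CC
F13 | step 7 | methyl 5-iodo-2-{4-methyl-4-[(triethylsilyl)oxy]pentyl}-4-oxo-4H-pyran-3-carboxylate | COC(=O)c1c(CCCC(C)(C)O[Si](CC)(CC)CC)occ(I)c1=O
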